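## Retrosynthetic overview
1. 16 ⇐ 15 (O15 desilylation) ⇐ 14. The last ring closure forms the C6–C7 bond and the γ-lactone in one visible-light photoredox/chromium allylation. It closes the ten-membered ring and sets C6 and C7 from C8.
2. 14 ⇐ 13. A 2,3-disubstituted furan serves as the latent (Z)-C3-ketone/C6-enal. Singlet oxygen unmasks it, and O10 then closes on C3 to give the 3(2H)-furanone.
3. 13 ⇐ 9. O8 is tigloylated, and C7 goes from CH2OTES to CHO, to the acrylate adduct (C11–C13), to the allylic bromide.
4. 9 ⇐ 4 + 8. The C1–C2 bond comes from acetylide addition to the lactone, followed by enynol → furan cycloisomerisation. Fragment 8 comes from butynediol, where trans-hydroalumination fixes the C4=C5 geometry.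
5. 4 ⇐ 1. C8 is bought, and C10 is set by anti-face methylation then hydroxylation of the lactone enolate. Ring order: sacrificial butyrolactone → furan → furanone → macrocycle plus α-methylene lactone.

Assumptions: germacrane numbering (C1–C15) is used for atom labels. A telescoped sequence with one purification counts as one step. Small atom-donating reagents (MeI, ethynylMgBr, tiglic acid, methyl propiolate and the like) are listed as reagents, not numbered.

## Route

**Step 1**
Reactants: 1, (S)-5-(hydroxymethyl)dihydrofuran-2(3H)-one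
Product: 2, (S)-5-{[(triethylsilyl)oxy]methyl}dihydrofuran-2(3H)-one
Conditions: TESCl, imidazole, CH2Cl2, 0 °C → rt
Reagents that add atoms: chlorotriethylsilane, CC[Si](Cl)(CC)CC
Why: Standard silylation gives a primary TES ether that survives the enolate and organolithium steps and can later be oxidised directly to the aldehyde, leaving the bought C8 centre untouched.

**Step 2**
Reactants: 2
Product: 3, (3R,5S)-3-methyl-5-{[(triethylsilyl)oxy]methyl}dihydrofuran-2(3H)-one (trans major)
Conditions: LDA, THF, –78 °C; MeI, –78 → –40 °C
Reagents that add atoms: iodomethane, CI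
Why: In this lactone enolate alkylation MeI enters anti to the C8 side chain, and the dr does not matter because this carbon is re-planarised in step 3.

**Step 3**
Reactants: 3
Product: 4, (3R,5S)-3-methyl-3-[(triethylsilyl)oxy]-5-{[(triethylsilyl)oxy]methyl}dihydrofuran-2(3H)-one
Conditions: KHMDS, THF, –78 °C; (±)-2-(phenylsulfonyl)-3-phenyloxaziridine; then TESCl, –78 → 0 °C
Reagents that add atoms: racemic Davis oxaziridine, O=S(=O)(c1ccccc1)N1OC1c1ccccc1; chlorotriethylsilane, CC[Si](Cl)(CC)CC
Why: In this enolate hydroxylation the oxidant attacks the tetrasubstituted enolate anti to the C8 CH2OTES group, so O10 ends trans to C7 (C10 = R, substrate control), and the potassium alkoxide is silylated in situ.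

**Step 4**
Reactants: 5, but-2-yne-1,4-diol
Product: 6, 4-[(tert-butyldiphenylsilyl)oxy]but-2-yn-1-ol
Conditions: 5 (3 equiv), TBDPSCl (1 equiv), imidazole, THF/DMF, 0 °C → rt
Reagents that add atoms: tert-butylchlorodiphenylsilane, CC(C)(C)[Si](Cl)(c1ccccc1)c1ccccc1
Why: Statistical monosilylation with excess cheap diol differentiates the future O15 (protected) from O6 (free).

**Step 5**
Reactants: 6
Product: 7, (Z)-4-[(tert-butyldiphenylsilyl)oxy]-3-iodobut-2-en-1-ol
Conditions: Red-Al, THF, 0 °C → rt; EtOAc; I2, –78 °C
Reagents that add atoms: iodine, II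
Why: Hydroxyl-directed trans-hydroalumination followed by iodinolysis places iodine on C4, cis to the C6 carbinol, which fixes the C4=C5 geometry of the target.

**Step 6**
Reactants: 7
Product: 8, (E)-3-{[(tert-butyldiphenylsilyl)oxy]methyl}pent-2-en-4-yn-1-ol (ethynyl cis to CH2OH; E only by CIP priority)
Conditions: HC≡CMgBr, ZnBr2, THF; 7, Pd(PPh3)4 (5 mol %), 0 °C → rt
Reagents that add atoms: ethynylmagnesium bromide, C#C[Mg]Br
Why: Negishi-type alkynylation of the alkenyl iodide proceeds with retention of geometry and gives the terminal enyne (C2≡C3) directly.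

**Step 7**
Reactants: 4 and 8
Product: 9, (3R,5S)-1-[3-({[tert-butyl(diphenyl)silyl]oxy}methyl)furan-2-yl]-5-hydroxy-3-methyl-3,6-bis[(triethylsilyl)oxy]hexan-2-one (in equilibrium with its cyclic C1 hemiketal)
Conditions: 8 (1.3 equiv), n-BuLi (2.6 equiv), THF, –78 °C; 4, –78 → –30 °C; NH4Cl; crude, Ph3PAuNTf2 (1 mol %), CH2Cl2, rt
Reagents that add atoms: none
Why: The alkynyllithium adds once to the γ-lactone (C1–C2 bond, stopping at the hemiketal), and the π-acid then drives the (Z)-2-en-4-yn-1-ol → furan cycloisomerisation (5-exo-dig attack of O6 on C3, then aromatisation), with silylated O10 unable to compete and C8/C10 untouched.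

**Step 8**
Reactants: 9
Product: 10, the C8 (E)-2-methylbut-2-enoate (tiglate) of 9: (2S,4R)-6-[3-(TBDPSO-methyl)furan-2-yl]-4-methyl-5-oxo-1,4-bis(triethylsilyloxy)hexan-2-yl tiglate
Conditions: tiglic acid, DCC, DMAP, CH2Cl2, rt
Reagents that add atoms: tiglic acid, C/C=C(\C)C(=O)O
Why: Steglich esterification of the only acylable carbinol drains the hemiketal through the open hydroxy-ketone with retention at C8, and the E-configured tiglate is the stable isomer.

**Step 9**
Reactants: 10
Product: 11, (2S,4R)-6-[3-(TBDPSO-methyl)furan-2-yl]-4-methyl-1,5-dioxo-4-(triethylsilyloxy)hexan-2-yl tiglate (C7 aldehyde)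
Conditions: (COCl)2, DMSO, CH2Cl2, –78 → –40 °C; i-Pr2NEt, → 0 °C
Reagents that add atoms: none
Why: Swern conditions oxidise an unhindered primary TES ether directly, so no free O7–H ever exists to accept the tiglate, while the tertiary TES ether, TBDPS ether and furan survive and the cold hindered base avoids C8 epimerisation.

**Step 10**
Reactants: 11
Product: 12, methyl (4S,6R)-8-[3-(TBDPSO-methyl)furan-2-yl]-3-hydroxy-6-methyl-2-methylidene-7-oxo-4-(tigloyloxy)-6-(triethylsilyloxy)octanoate (C7 carbinol epimers)
Conditions: DIBAL-H, NMO, THF, 0 °C; methyl propiolate; then 11, 0 °C → rt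
Reagents that add atoms: methyl propiolate, C#CC(=O)OC
Why: Vinylalumination (addition of the α-(methoxycarbonyl)vinylalane to the aldehyde) gives the Morita–Baylis–Hillman-type adduct without amine base, which avoids C8 epimerisation, tiglate migration and aldol attack by the acidic furfuryl ketone, and the new carbinol centre is erased in step 11.

**Step 11**
Reactants: 12
Product: 13, methyl (2Z,4S,6R)-2-(bromomethyl)-8-[3-(TBDPSO-methyl)furan-2-yl]-6-methyl-7-oxo-4-(tigloyloxy)-6-(triethylsilyloxy)oct-2-enoate
Conditions: PBr3, Et2O, –10 °C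
Reagents that add atoms: phosphorus tribromide, BrP(Br)Br
Why: SN2′ bromination of the Baylis–Hillman-type alcohol gives the conjugated (Z)-2-(bromomethyl)enoate and leaves C8 untouched.

**Step 12**
Reactants: 13
Product: 14, methyl (2Z,4S)-2-(bromomethyl)-5-[(2R)-5-{(2Z)-1-[(tert-butyldiphenylsilyl)oxy]-4-oxobut-2-en-2-yl}-2-methyl-3-oxo-2,3-dihydrofuran-2-yl]-4-(tigloyloxy)pent-2-enoate
Conditions: O2, TPP (1 mol %), white LEDs, CH2Cl2, –78 °C; PPh3 (1.0 equiv), –78 → –20 °C; then 48 % aq HF, MeCN, 0 °C
Reagents that add atoms: oxygen, O=O (supplies one carbonyl O of the intermediate enedione; the net O count is unchanged after loss of water)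
Why: Furan [4+2] photooxygenation and reduction gives the cis-enedione (C3 ketone and C6 enal, Z geometry inherited from the ring), after which acid removes the tertiary TES and the α′-hydroxy-1,3-diketone cyclodehydrates to the 3(2H)-furanone, while the electron-poor alkenes, bromide and TBDPS ether are inert and C10 is not involved.

**Step 13**
Reactants: 14
Product: 15, 15-O-TBDPS-lychnophorolide B (6R,7R,8S,10R; 4Z)
Conditions: 4CzIPN (2 mol %), CrCl3·3THF (15 mol %), Hantzsch ester (1.5 equiv), degassed THF/DMF 9:1, 450 nm LEDs, 25 °C, 14 added by syringe pump over 12 h (final 1 mM); then PPTS (cat.), CH2Cl2, rt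
Reagents that add atoms: none
Why: Proposed new method: a chromium-catalytic, light-driven Nozaki–Hiyama-type (2-alkoxycarbonyl)allylation run as a macrocyclisation–lactonisation, in which excited 4CzIPN is reductively quenched by the Hantzsch ester, its radical anion reduces Cr(III) to Cr(II), two Cr(II) convert the activated allyl bromide via the allyl radical into the (E)-allylchromium(III), this adds through C7 to the C6 enal in a chair Zimmerman–Traxler transition state (anti, giving the trans-6,7 lactone) on the face anti to the C8–O bond with H8 eclipsing the ester (Felkin–Anh/A1,3 control, giving 7R and 6R), the alkoxide lactonises on the methyl ester and pyridinium protonolysis returns Cr(III), and any E-enal is recycled by energy transfer; the closest known chemistry is the stoichiometric CrCl2/Zn Barbier macrocyclisation of bromomethyl-enoate enals to germacranolides and the intermolecular photoredox/chromium allylation of aldehydes.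

**Step 14**
Reactants: 15
Product: 16, lychnophorolide B
Conditions: HF·pyridine, THF, 0 °C → rt
Reagents that add atoms: none
Why: Acidic fluoride desilylation frees the C15 alcohol without touching the tiglate, α-methylene lactone, furanone or any stereocentre.

## Compound list
1 | (S)-5-(hydroxymethyl)dihydrofuran-2(3H)-one | OC[C@@H]1CCC(=O)O1 | starting material
2 | O7-TES lactone | CC[Si](CC)(CC)OC[C@@H]1CCC(=O)O1 | intermediate
3 | (3R,5S)-α-methyl lactone | C[C@@H]1C[C@@H](CO[Si](CC)(CC)CC)OC1=O | intermediate
4 | (3R,5S)-α-methyl-α-OTES lactone | C[C@@]1(O[Si](CC)(CC)CC)C[C@@H](CO[Si](CC)(CC)CC)OC1=O | intermediate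
5 | but-2-yne-1,4-diol | OCC#CCO | starting material
6 | mono-TBDPS butynediol | OCC#CCO[Si](c1ccccc1)(c1ccccc1)C(C)(C)C | intermediate
7 | (Z)-iodoalkenol | OC/C=C(\I)CO[Si](c1ccccc1)(c1ccccc1)C(C)(C)C | intermediate
8 | enynol (ethynyl cis to CH2OH) | OC/C=C(\C#C)CO[Si](c1ccccc1)(c1ccccc1)C(C)(C)C | intermediate
9 | furyl hydroxy-ketone | CC[Si](CC)(CC)OC[C@@H](O)C[C@@](C)(O[Si](CC)(CC)CC)C(=O)Cc1occc1CO[Si](c2ccccc2)(c2ccccc2)C(C)(C)C | intermediate
10 | C8 tiglate | CC[Si](CC)(CC)OC[C@@H](OC(=O)/C(C)=C/C)C[C@@](C)(O[Si](CC)(CC)CC)C(=O)Cc1occc1CO[Si](c2ccccc2)(c2ccccc2)C(C)(C)C | intermediate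
11 | C7 aldehyde | O=C[C@@H](OC(=O)/C(C)=C/C)C[C@@](C)(O[Si](CC)(CC)CC)C(=O)Cc1occc1CO[Si](c2ccccc2)(c2ccccc2)C(C)(C)C | intermediate
12 | Baylis–Hillman-type alcohol | C=C(C(=O)OC)C(O)[C@@H](OC(=O)/C(C)=C/C)C[C@@](C)(O[Si](CC)(CC)CC)C(=O)Cc1occc1CO[Si](c2ccccc2)(c2ccccc2)C(C)(C)C | intermediate
13 | (Z)-allylic bromide, furan | COC(=O)/C(CBr)=C/[C@@H](OC(=O)/C(C)=C/C)C[C@@](C)(O[Si](CC)(CC)CC)C(=O)Cc1occc1CO[Si](c2ccccc2)(c2ccccc2)C(C)(C)C | intermediate
14 | furanone (Z)-enal allylic bromide | COC(=O)/C(CBr)=C/[C@@H](OC(=O)/C(C)=C/C)C[C@@]1(C)OC(=CC1=O)/C(CO[Si](c2ccccc2)(c2ccccc2)C(C)(C)C)=C\C=O | intermediate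
15 | 15-O-TBDPS-lychnophorolide B | C=C1C(=O)O[C@@H]2/C=C(/CO[Si](c4ccccc4)(c4ccccc4)C(C)(C)C)C3=CC(=O)[C@@](C)(C[C@H](OC(=O)/C(C)=C/C)[C@@H]12)O3 | intermediate
16 | lychnophorolide B | C=C1C(=O)O[C@@H]2/C=C(/CO)C3=CC(=O)[C@@](C)(C[C@H](OC(=O)/C(C)=C/C)[C@@H]12)O3 | target

## Step count and risks
Total steps: 14, with the telescoped sequences in steps 3, 7 and 12 each counted once.
Longest linear sequence: 11 (steps 1–3, then 7–14; the branch 4–6, then 7–14, is also 11).

Steps most likely to fail:

1. **Step 13 (proposed new step).**
   - Risks: hydrodebromination, oligomerisation, reduction of the ene-dicarbonyl chromophore, or the wrong C6/C7 diastereomer.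
   - Fallback (known chemistry only, different ring-closure order): make C6–C7 intermolecularly by a stoichiometric CrCl2 Hiyama–Nozaki/Dreiding–Schmidt allylation–lactonisation of a (Z)-enynal with the C7 allyl bromide. Then close the ten-membered ring at C1–C2 by intramolecular Nozaki–Hiyama–Kishi addition of an alkynyl iodide to a C1 aldehyde. Finish with DMP oxidation, Au(I)-catalysed transannular 5-endo cyclisation to the furanone, and tigloylation.

2. **Step 12 (furan → furanone/enal cascade).**
   - Risks: intramolecular aldol of the 1,3-diketone onto the enal (giving a cyclopentenone), Z/E leakage, or loss of the bromide to the reductant.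
   - Fallback: abandon the furan mask. Silylate O6 of 8, leave O10 free, and form the furanone early by the known Au(I) cyclisation of the α′-hydroxy-ynone. Generate the enal at the end by selective desilylation and MnO2 oxidation. This costs two more steps.

3. **Step 10 (C7 homologation of the α-acyloxy aldehyde beside an enolisable ketone).**
   - Risks: low conversion, C8 epimerisation, tiglate migration, or C2→C7 aldol.
   - Fallback: change the order. Oxidise 4 to the lactone aldehyde, where O8 and C1 are locked and there is no ketone or ester to migrate, and run a classical DABCO Morita–Baylis–Hillman reaction there. Silylate the carbinol, and only then add dilithiated 8 to the lactone and continue.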